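If a flask is judged at a fixed time, I ask first where it must end and then how fast it gets there, and that is how I took these flasks.

in all of them: initiator 10 mol%
- blue: substrate 0.013 M; coupling partner 1.2 equiv; scavenger 0.80 equiv; temperature 110 °C; run made earlier
- amber: substrate 0.013 M; coupling partner 0.60 equiv; scavenger 1.2 equiv; temperature 110 °C; run made earlier
- ash: substrate 0.013 M; coupling partner 1.20 equiv; scavenger 1.20 equiv; temperature 140 °C; time 10 min
- cedar: substrate 0.040 M; coupling partner 1.20 equiv; scavenger 1.20 equiv; temperature 110 °C; time 10 min
- elm: substrate 0.040 M; coupling partner 1.20 equiv; scavenger 1.20 equiv; temperature 140 °C; time 10 min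
- larch: substrate 0.013 M; coupling partner 1.20 equiv; scavenger 1.20 equiv; temperature 110 °C; time 10 min

| run | time / min | product / % | substrate / % |
|---|---|---|---|
| blue | 0.250 | 4.8 | 94.6 |
| blue | 0.667 | 11.8 | 88.0 |
| blue | 1.33 | 20.5 | 79.3 |
| blue | 2.00 | 29.6 | 71.8 |
| blue | 2.50 | 33.7 | 65.4 |
| blue | 4.00 | 48.0 | 53.0 |
| amber | 0.250 | 3.6 | 98.7 |
| amber | 0.667 | 4.8 | 94.0 |
| amber | 1.33 | 10.2 | 88.9 |
| amber | 2.00 | 16.6 | 86.0 |
| amber | 2.50 | 16.2 | 81.6 |
| amber | 4.00 | 24.4 | 73.8 |

(standard deviation of a reading: 1 percentage point)

- the numbers in the tables scatter by 1 percentage point (one standard deviation)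
- the earlier runs do not show what temperature does; that part of a forecast is a guess
- no earlier run changes the charge of initiator; that part of a forecast is a guess

- the flasks put in order of amount of product, in percent of the substrate charged, best first, at 10 min (ash / cedar / elm / larch)
- the amount of product, in percent of the substrate charged of the flask you put first, at 10 min
- the amount of product, in percent of the substrate charged of the flask you put last, at 10 min

For the end, I assumed one coupling partner per product, so with 1.20 equiv of it the substrate was the limiting reagent in each flask and the ceiling was 100 %.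

The fastest rung lay below the first reading: in blue, product and substrate added up to 99.4 % at 0.250 min and 101 % at 4.00 min, so within the scatter no visible share stood between them.

The next rung came from blue's last reading:

half-time = ln 2 × 4.00 min / ln(100 % / 53.0 %) = 4.37 min

I carried this reading as the partner clock, the time in which substrate halves at a given charge of coupling partner. Amber's clock read 9.13 min, twice blue's, on half the partner. Amber also differed in scavenger, so giving that ratio to the partner was my judgement.

Larch differed from blue in scavenger, and I gave it blue's clock:

10 min / 4.37 min = 2.29 clocks, substrate left 20.4 %, product 79.6 %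

Partner falls along with substrate, so I took that product as an upper figure. No run changed the concentration, but if the pair meet bimolecularly, cedar's clock is 1.42 min, far shorter than 10 min. Ash and elm were guesses, since no run showed temperature, so I committed to larch last and left the others unranked near the ceiling.

The forecast, lower than my figure for larch, gave elm > ash > cedar > larch, 97 % on top and 69 % for larch, and said “Ash versus cedar is the uncertain pair”.

The flasks gave cedar > elm > ash > larch, with cedar at 88.5 % and larch at 74.1 %. Elm had 0 % substrate left at 10.0 min yet held 86.0 % product, with 14.0 % of the substrate charged as ended chains against 2.68 % in cedar.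

    2 first chain carrier → ended chains (k = 5.00 × 10⁷ /M/s, Ea = 10.0 kJ/mol)
    scavenger + released group → scavenged by-product (k = 14.0 /M/s, Ea = 65.0 kJ/mol)
    substrate + initiating radical → capped initiator + first chain carrier (k = 1.10 × 10⁶ /M/s, Ea = 21.0 kJ/mol)
    coupling partner + first chain carrier ⇌ product + second chain carrier (K = 2.20, k = 34000 /M/s, Ea = 15.0 kJ/mol, ΔH = −51.0 kJ/mol)
    substrate + second chain carrier → released group + first chain carrier (k = 83000 /M/s, Ea = 14.0 kJ/mol)
    coupling partner ⇌ dormant form (K = 0.670, k = 8.00 × 10⁻⁴ /s, Ea = 129 kJ/mol, ΔH = −10.0 kJ/mol)
    coupling partner + released group ⇌ idle adduct, settled at all times (K = 630 /M, ΔH = −30.0 kJ/mol)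
    initiator → 2 initiating radical (k = 2.40 × 10⁻⁴ /s, Ea = 106 kJ/mol)
    (constants at 110 °C)

Larch's 23.3 % of substrate reads as a clock of 4.76 min, and cedar's 8.79 % reads as 2.85 min, longer than the 1.42 min I had scaled. Scaled by partner from cedar's reading, the clock of cedar's neighbour with 0.480 equiv of partner is 7.12 min, shorter than 10 min, but on my count of one partner per product that charge set a ceiling of 0.480 equiv, so there the clock gauged pace and did not promise a halving. That neighbour gave 39.9 % product, with 7.55 % of its own partner charge left.

The runs stem from a simulated flask on assumed constants.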